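Tuesday's run and Monday's run both level off in links, and I take that levelling to mean that the second end groups, the limiting reagent, have stopped feeding links.

| flask | first end groups | second end groups | third end groups | remark | time |
|---|---|---|---|---|---|
| Wednesday's | 0.050 M | 0.38 equiv | 0.50 equiv | run made earlier |  |
| Tuesday's | 0.050 M | 0.81 equiv | 0.50 equiv | run made earlier |  |
| Monday's | 0.030 M | 1.05 equiv | 0.50 equiv | run made earlier |  |
| alder | 0.030 M | 0.530 equiv | 0.500 equiv |  | 80 min |
| elm | 0.050 M | 1.05 equiv | 0.500 equiv |  | 80 min |

| run | time / min | links / % |
|---|---|---|
| Wednesday's | 3.00 | 8 |
| Wednesday's | 8.00 | 10 |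
| Wednesday's | 15.0 | 14 |
| Wednesday's | 40.0 | 20 |
| Tuesday's | 5.00 | 20 |
| Tuesday's | 15.0 | 29 |
| Tuesday's | 25.0 | 30 |
| Tuesday's | 40.0 | 27 |
| Monday's | 5.00 | 19 |
| Monday's | 15.0 | 28 |
| Monday's | 25.0 | 32 |
| Monday's | 40.0 | 32 |

(scatter of a reading: 2 percentage points)

- in percentages every species weighs as the first end groups in it: one self-condensation product counts as two
- steps thought possible: 2 first end groups -> self-condensation product; second end groups -> decomposed reagent; second end groups + third end groups -> links of the second sort; first end groups + second end groups -> links; third end groups <-> dormant form
- where the amount of first end groups changes, what is given in equivalents or mol% on it follows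

- which of the two ends with the higher amount of links, in percent of the first end groups charged ("neither" if they lie within 2 percentage points) (alder / elm / neither)
- links at the end, in percent of the first end groups charged, alder
- links at the end, in percent of the first end groups charged, elm

I divide the mean of the two last readings by the equivalents of second end groups charged. This gives 0.352 for Tuesday's run at 0.050 M and 0.305 for Monday's run at 0.030 M. I call this ratio the link yield: the fraction of first end groups charged that ends as links, per equivalent of second end groups charged. Elm has Tuesday's concentration, so I reckon 36.9% for it, and alder has Monday's, so I reckon 16.2%. But Wednesday's last reading, at Tuesday's concentration and a smaller charge, gives 0.526, so the ratio as read differs with the charge and my alder figure may be low.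

The forecast names elm as the higher and sets alder at 22% (range 16% to 28%). It sets elm at 43% (range 35% to 52%), higher than my figure for elm, saying of elm that “the extra reagent goes largely to links”.

The flasks give 18.0% for alder and 38.0% for elm, so elm ends higher.

    2 first end groups → self-condensation product (k = 0.0470 M⁻¹ s⁻¹)
    second end groups → decomposed reagent (k = 8.80 × 10⁻⁴ s⁻¹)
    second end groups + third end groups → links of the second sort (k = 7.80 × 10⁻⁴ M⁻¹ s⁻¹)
    first end groups + second end groups → links (k = 0.0390 M⁻¹ s⁻¹)
    third end groups ⇌ dormant form (K = 5.60, k = 3.40 × 10⁻⁴ s⁻¹)

In alder, first end groups go into self-condensation product at 4.5 times the rate at which they go into links at the start, and at 52 times that rate at 80.0 min. By then the second end groups in alder stand at 0.539% of their charge. The link yield comes out at 0.339 for alder, where the readings of Monday's run gave 0.305, and at 0.361 for elm, where the readings of Tuesday's run gave 0.352. A neighbour of alder charged with 0.900 equiv, for which Monday's yield gives 27.5%, ends at 28.8%.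

The readings were generated by integration on assumed constants.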